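**Strategy.** The target is a cis-fused decalin: H5, the C10 methyl (C20), the C9 side chain and the C4 acetoxymethyl group all lie on one face. The route rests on disconnecting ring B at C9–C10 and C5–C6 by a Diels–Alder reaction between a ring A cyclohexenecarbaldehyde, whose formyl group is the latent C20 methyl, and an (E)-diene carrying C6–C9, C11, C12 and C17. In one operation the cycloaddition closes ring B and relays the single catalysis-derived stereocentre C4 to C5, C10 and C9, exploiting the cis A/B fusion and the contiguous C5–C10–C9 triad. The precursors are enal 8 and diene 12.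

Key step: step 7

Numbering: labdane numbering is used (ring A = C1–C5, C10; ring B = C5–C10; C17 = exocyclic methylene carbon; C18 = methyl and C19 = acetoxymethyl carbon on C4; C20 = methyl on C10; C11–C12 = ethylene linker; C13–C16 = butenolide).
Assumption: 3-bromofuran-2(5H)-one (20) is taken as a commercial reagent.

Step 1
Reactants: 1 3-methylcyclohex-2-en-1-one; 2 (chloromethyl)dimethyl(propan-2-yloxy)silane
Product: 5 (3R)-3-{[dimethyl(propan-2-yloxy)silyl]methyl}-3-methylcyclohex-1-en-1-yl trifluoromethanesulfonate, via Grignard reagent 3 (not isolated), via magnesium enolate 4 (not isolated)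
Conditions: 2, Mg, Et2O; then 1, Cu(OTf)2 (cat.), chiral C2-symmetric imidazolinium salt (carbene precursor, cat.), Et2O, −30 °C; then PhNTf2, THF, −30 °C → rt
Reagents that add atoms: N-phenylbis(trifluoromethanesulfonimide), O=S(=O)(N(c1ccccc1)S(=O)(=O)C(F)(F)F)C(F)(F)F
Why: Copper-catalysed asymmetric conjugate addition of a Grignard reagent to a β-substituted cyclohexenone should create the quaternary C4 centre (ligand enantiomer chosen to give R), and the regiodefined magnesium enolate is trapped on oxygen as the enol triflate.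

Step 2
Reactants: 5 (3R)-3-{[dimethyl(propan-2-yloxy)silyl]methyl}-3-methylcyclohex-1-en-1-yl trifluoromethanesulfonate
Product: 6 (3R)-3-(hydroxymethyl)-3-methylcyclohex-1-en-1-yl trifluoromethanesulfonate
Conditions: H2O2 (30 % aq.), KF, KHCO3, THF/MeOH, rt
Reagents that add atoms: hydrogen peroxide, OO
Why: Tamao–Fleming oxidation of the alkoxysilane replaces C–Si by C–OH at a non-stereogenic carbon, and the bicarbonate-buffered peroxide should leave the enol triflate untouched.

Step 3
Reactants: 6 (3R)-3-(hydroxymethyl)-3-methylcyclohex-1-en-1-yl trifluoromethanesulfonate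
Product: 7 [(1R)-1-methyl-3-(trifluoromethanesulfonyloxy)cyclohex-2-en-1-yl]methyl acetate
Conditions: Ac2O, pyridine, DMAP (cat.), CH2Cl2, 0 °C → rt
Reagents that add atoms: acetic anhydride, CC(=O)OC(C)=O
Why: DMAP-catalysed O-acetylation installs the acetate of the target early, where it also becomes the larger of the two C4 substituents.

Step 4
Reactants: 7 [(1R)-1-methyl-3-(trifluoromethanesulfonyloxy)cyclohex-2-en-1-yl]methyl acetate
Product: 8 [(1R)-3-formyl-1-methylcyclohex-2-en-1-yl]methyl acetate
Conditions: CO (1 atm), Bu3SnH (slow addition), Pd(PPh3)4 (cat.), LiCl, THF, 50 °C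
Reagents that add atoms: carbon monoxide, [C-]#[O+]
Why: Palladium-catalysed reductive carbonylation of an enol triflate (oxidative addition to zerovalent palladium, CO insertion, hydride transfer from tin) should give the conjugated aldehyde without touching C4.

Step 5
Reactants: 9 3-methyl-2,5-dihydrothiophene 1,1-dioxide; 10 tert-butyl(2-iodoethoxy)dimethylsilane
Product: 11 (2RS)-2-(2-{[tert-butyl(dimethyl)silyl]oxy}ethyl)-3-methyl-2,5-dihydrothiophene 1,1-dioxide
Conditions: LiN(SiMe3)2 (added to the mixture of 9 and 10), THF/HMPA, −78 °C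
Reagents that add atoms: none
Why: α-Sulfonyl carbanion alkylation of 3-methyl-3-sulfolene takes place at C2, next to the methyl-bearing carbon, when the anion is trapped in situ at low temperature.

Step 6
Reactants: 11 (2RS)-2-(2-{[tert-butyl(dimethyl)silyl]oxy}ethyl)-3-methyl-2,5-dihydrothiophene 1,1-dioxide
Product: 12 tert-butyl(dimethyl){[(3E)-4-methylhexa-3,5-dien-1-yl]oxy}silane
Conditions: toluene, pyridine (cat.), 110 °C
Reagents that add atoms: none
Why: Thermal cheletropic extrusion of SO2 is disrotatory and should deliver the (E)-1-substituted diene stereospecifically.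

Step 7
Reactants: 8 [(1R)-3-formyl-1-methylcyclohex-2-en-1-yl]methyl acetate; 12 tert-butyl(dimethyl){[(3E)-4-methylhexa-3,5-dien-1-yl]oxy}silane
Product: 13 [(1R,4aR,5R,8aS)-5-(2-{[tert-butyl(dimethyl)silyl]oxy}ethyl)-4a-formyl-1,6-dimethyl-1,2,3,4,4a,5,8,8a-octahydronaphthalen-1-yl]methyl acetate
Conditions: Me2AlCl (2 equiv), CH2Cl2, −78 → −20 °C
Reagents that add atoms: none
Why: Lewis-acid-promoted Diels–Alder reaction: Me2AlCl binds the formyl oxygen of 8 and the diene adds in a concerted but asynchronous [4+2] mode, the unsubstituted terminus C6 bonding first to the β-carbon C5 and the substituted terminus C9 then closing onto C10. The closest known reactions are the Lewis-acid-catalysed cycloadditions of cyclohex-1-enecarbaldehydes and of 4,4-disubstituted cyclohex-2-enones with acyclic dienes, which give cis-fused decalins with an angular substituent. Ring B is closed by this intermolecular [4+2] cycloaddition, which forms C9–C10 and C5–C6 suprafacially on the ring A alkene, so H5 and the angular formyl group (the later C20 methyl) must be cis. C9 is set by the endo rule: the formyl group sits under the diene, so the (E)-substituent of the diene (C11) should end up cis to it. The face is chosen by the quaternary C4 centre, the diene adding anti to the larger acetoxymethyl group and syn to the methyl group, so that C6 is cis to C18. The regiochemistry needed (C9 to C10) is secured by the 1-alkyl substituent of the diene and by the neopentyl character of C5, which both direct the unsubstituted diene terminus to C5.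

Step 8
Reactants: 13 [(1R,4aR,5R,8aS)-5-(2-{[tert-butyl(dimethyl)silyl]oxy}ethyl)-4a-formyl-1,6-dimethyl-1,2,3,4,4a,5,8,8a-octahydronaphthalen-1-yl]methyl acetate
Product: 15 [(1R,4aS,5R,8aR)-5-(2-{[tert-butyl(dimethyl)silyl]oxy}ethyl)-1,4a,6-trimethyl-1,2,3,4,4a,5,8,8a-octahydronaphthalen-1-yl]methyl acetate, via tosylhydrazone 14 (not isolated)
Conditions: TsNHNH2, EtOH, 60 °C; then catecholborane, CHCl3, 0 °C; NaOAc·3H2O, reflux
Reagents that add atoms: none
Why: Catecholborane reduction of the tosylhydrazone and loss of N2 from the resulting diazene (a mild Wolff–Kishner-type deoxygenation) should turn the angular formyl group into the C10 methyl group while sparing the acetate, the silyl ether and the alkene.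

Step 9
Reactants: 15 [(1R,4aS,5R,8aR)-5-(2-{[tert-butyl(dimethyl)silyl]oxy}ethyl)-1,4a,6-trimethyl-1,2,3,4,4a,5,8,8a-octahydronaphthalen-1-yl]methyl acetate
Product: 16 [(1R,4aR,5S,7RS,8aR)-5-(2-{[tert-butyl(dimethyl)silyl]oxy}ethyl)-7-chloro-1,4a-dimethyl-6-methylidenedecahydronaphthalen-1-yl]methyl acetate
Conditions: Ca(OCl)2, CO2 (solid), CH2Cl2/H2O, 0 °C
Reagents that add atoms: calcium hypochlorite, [Ca+2].[O-]Cl.[O-]Cl
Why: Ene-type allylic chlorination with hypochlorous acid (chloronium formation with chlorine on the less substituted C7, proton loss from the C17 methyl group) should move the double bond into the exocyclic position; the new C7 centre is not controlled and is removed in step 10.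

Step 10
Reactants: 16 [(1R,4aR,5S,7RS,8aR)-5-(2-{[tert-butyl(dimethyl)silyl]oxy}ethyl)-7-chloro-1,4a-dimethyl-6-methylidenedecahydronaphthalen-1-yl]methyl acetate
Product: 17 [(1R,4aS,5R,8aR)-5-(2-{[tert-butyl(dimethyl)silyl]oxy}ethyl)-1,4a-dimethyl-6-methylidenedecahydronaphthalen-1-yl]methyl acetate
Conditions: Pd(OAc)2 (cat.), PBu3 (cat.), HCO2H, Et3N, 1,4-dioxane, 80 °C
Reagents that add atoms: none
Why: Palladium-catalysed hydrogenolysis of the allylic chloride with formate (Tsuji–Trost-type reduction) delivers hydride to the more substituted terminus C7 of the π-allyl complex and should therefore keep the exocyclic methylene group, both C7 epimers converging.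

Step 11
Reactants: 17 [(1R,4aS,5R,8aR)-5-(2-{[tert-butyl(dimethyl)silyl]oxy}ethyl)-1,4a-dimethyl-6-methylidenedecahydronaphthalen-1-yl]methyl acetate
Product: 18 [(1R,4aS,5R,8aR)-5-(2-hydroxyethyl)-1,4a-dimethyl-6-methylidenedecahydronaphthalen-1-yl]methyl acetate
Conditions: HF·pyridine, pyridine, THF, 0 °C → rt
Reagents that add atoms: none
Why: Buffered fluoride cleaves the primary silyl ether and should leave the acetate and the acid-sensitive exocyclic alkene intact.

Step 12
Reactants: 18 [(1R,4aS,5R,8aR)-5-(2-hydroxyethyl)-1,4a-dimethyl-6-methylidenedecahydronaphthalen-1-yl]methyl acetate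
Product: 19 [(1R,4aS,5R,8aR)-5-(2-iodoethyl)-1,4a-dimethyl-6-methylidenedecahydronaphthalen-1-yl]methyl acetate
Conditions: I2, PPh3, imidazole, CH2Cl2, 0 °C → rt
Reagents that add atoms: iodine, II
Why: Appel-type iodination converts the primary alcohol into the iodide by SN2 displacement of the oxyphosphonium group.

Step 13
Reactants: 19 [(1R,4aS,5R,8aR)-5-(2-iodoethyl)-1,4a-dimethyl-6-methylidenedecahydronaphthalen-1-yl]methyl acetate; 20 3-bromofuran-2(5H)-one
Product: 22 [(1R,4aS,5R,8aR)-1,4a-dimethyl-6-methylidene-5-[2-(2-oxo-2,5-dihydrofuran-3-yl)ethyl]decahydronaphthalen-1-yl]methyl acetate, via alkylzinc iodide 21 (not isolated)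
Conditions: Zn dust (I2-activated), DMA, 40 °C; then 20, Pd2(dba)3 (cat.), SPhos (cat.), THF, rt
Reagents that add atoms: none
Why: Zinc insertion into the primary iodide followed by Negishi cross-coupling with the α-bromobutenolide should form the C12–C13 bond under conditions that tolerate the ester, the lactone and the exocyclic alkene.

**Compound list**
1 | 3-methylcyclohex-2-en-1-one | CC1=CC(=O)CCC1 | starting material
2 | (chloromethyl)dimethyl(propan-2-yloxy)silane | CC(C)O[Si](C)(C)CCl | starting material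
3 | {[dimethyl(propan-2-yloxy)silyl]methyl}magnesium chloride | CC(C)O[Si](C)(C)C[Mg]Cl | intermediate
4 | chloromagnesium enolate of (3R)-3-{[dimethyl(propan-2-yloxy)silyl]methyl}-3-methylcyclohexanone (enolate double bond towards the quaternary carbon) | Cl[Mg]OC1=C[C@](C)(C[Si](C)(C)OC(C)C)CCC1 | intermediate
5 | (3R)-3-{[dimethyl(propan-2-yloxy)silyl]methyl}-3-methylcyclohex-1-en-1-yl trifluoromethanesulfonate | FC(F)(F)S(=O)(=O)OC1=C[C@](C)(C[Si](C)(C)OC(C)C)CCC1 | intermediate
6 | (3R)-3-(hydroxymethyl)-3-methylcyclohex-1-en-1-yl trifluoromethanesulfonate | FC(F)(F)S(=O)(=O)OC1=C[C@](C)(CO)CCC1 | intermediate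
7 | [(1R)-1-methyl-3-(trifluoromethanesulfonyloxy)cyclohex-2-en-1-yl]methyl acetate | FC(F)(F)S(=O)(=O)OC1=C[C@](C)(COC(C)=O)CCC1 | intermediate
8 | [(1R)-3-formyl-1-methylcyclohex-2-en-1-yl]methyl acetate | O=CC1=C[C@](C)(COC(C)=O)CCC1 | intermediate
9 | 3-methyl-2,5-dihydrothiophene 1,1-dioxide | CC1=CCS(=O)(=O)C1 | starting material
10 | tert-butyl(2-iodoethoxy)dimethylsilane | CC(C)(C)[Si](C)(C)OCCI | starting material
11 | (2RS)-2-(2-{[tert-butyl(dimethyl)silyl]oxy}ethyl)-3-methyl-2,5-dihydrothiophene 1,1-dioxide (racemic) | CC1=CCS(=O)(=O)C1CCO[Si](C)(C)C(C)(C)C | intermediate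
12 | tert-butyl(dimethyl){[(3E)-4-methylhexa-3,5-dien-1-yl]oxy}silane | C=C/C(C)=C/CCO[Si](C)(C)C(C)(C)C | intermediate
13 | [(1R,4aR,5R,8aS)-5-(2-{[tert-butyl(dimethyl)silyl]oxy}ethyl)-4a-formyl-1,6-dimethyl-1,2,3,4,4a,5,8,8a-octahydronaphthalen-1-yl]methyl acetate (cis-fused; H5, formyl, C11 chain and CH2OAc on one face) | CC1=CC[C@H]2[C@](C)(COC(C)=O)CCC[C@@]2(C=O)[C@@H]1CCO[Si](C)(C)C(C)(C)C | intermediate
14 | (E)-4-methylbenzenesulfonylhydrazone of aldehyde 13, ring stereocentres as in 13 | CC1=CC[C@H]2[C@](C)(COC(C)=O)CCC[C@@]2(/C=N/NS(=O)(=O)c3ccc(C)cc3)[C@@H]1CCO[Si](C)(C)C(C)(C)C | intermediate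
15 | [(1R,4aS,5R,8aR)-5-(2-{[tert-butyl(dimethyl)silyl]oxy}ethyl)-1,4a,6-trimethyl-1,2,3,4,4a,5,8,8a-octahydronaphthalen-1-yl]methyl acetate | CC1=CC[C@H]2[C@](C)(COC(C)=O)CCC[C@@]2(C)[C@@H]1CCO[Si](C)(C)C(C)(C)C | intermediate
16 | [(1R,4aR,5S,7RS,8aR)-5-(2-{[tert-butyl(dimethyl)silyl]oxy}ethyl)-7-chloro-1,4a-dimethyl-6-methylidenedecahydronaphthalen-1-yl]methyl acetate (mixture of C7 epimers) | C=C1C(Cl)C[C@H]2[C@](C)(COC(C)=O)CCC[C@@]2(C)[C@@H]1CCO[Si](C)(C)C(C)(C)C | intermediate
17 | [(1R,4aS,5R,8aR)-5-(2-{[tert-butyl(dimethyl)silyl]oxy}ethyl)-1,4a-dimethyl-6-methylidenedecahydronaphthalen-1-yl]methyl acetate | C=C1CC[C@H]2[C@](C)(COC(C)=O)CCC[C@@]2(C)[C@@H]1CCO[Si](C)(C)C(C)(C)C | intermediate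
18 | [(1R,4aS,5R,8aR)-5-(2-hydroxyethyl)-1,4a-dimethyl-6-methylidenedecahydronaphthalen-1-yl]methyl acetate | C=C1CC[C@H]2[C@](C)(COC(C)=O)CCC[C@@]2(C)[C@@H]1CCO | intermediate
19 | [(1R,4aS,5R,8aR)-5-(2-iodoethyl)-1,4a-dimethyl-6-methylidenedecahydronaphthalen-1-yl]methyl acetate | C=C1CC[C@H]2[C@](C)(COC(C)=O)CCC[C@@]2(C)[C@@H]1CCI | intermediate
20 | 3-bromofuran-2(5H)-one | O=C1OCC=C1Br | starting material
21 | alkylzinc iodide derived from 19 (zinc on C12), stereocentres as in 19 | C=C1CC[C@H]2[C@](C)(COC(C)=O)CCC[C@@]2(C)[C@@H]1CC[Zn]I | intermediate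
22 | [(1R,4aS,5R,8aR)-1,4a-dimethyl-6-methylidene-5-[2-(2-oxo-2,5-dihydrofuran-3-yl)ethyl]decahydronaphthalen-1-yl]methyl acetate (CNP0350004.1) | C=C1CC[C@H]2[C@](C)(COC(C)=O)CCC[C@@]2(C)[C@@H]1CCC1=CCOC1=O | target

**Step count.** Total: 13 steps. Longest linear sequence: 11 steps (steps 1–4 and 7–13); the diene branch is steps 5–6.

**Steps most likely to fail**

1. Step 7. The leading bond has to form at the neopentyl carbon C5, so the cycloaddition may be slower than Lewis-acid-induced oligomerisation of diene 12; discrimination between the two faces at C4 may also be too small. Fallback (ionic Diels–Alder reaction): from 8, acetalisation with 1,2-bis(trimethylsilyloxy)ethane and catalytic TMSOTf at −78 °C should give [(1R)-3-(1,3-dioxolan-2-yl)-1-methylcyclohex-2-en-1-yl]methyl acetate F1 without double-bond migration. TMSOTf in CH2Cl2 at −78 °C opens F1 to an alkoxy-allyl cation, a far stronger dienophile, which should add 12 in the same regio- and stereochemical sense to give the dioxolane of the cycloadduct, [(1R,4aR,5R,8aS)-5-(2-{[tert-butyl(dimethyl)silyl]oxy}ethyl)-4a-(1,3-dioxolan-2-yl)-1,6-dimethyl-1,2,3,4,4a,5,8,8a-octahydronaphthalen-1-yl]methyl acetate F2. Mild hydrolysis (PPTS, wet acetone) comes back to the route at 13.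

2. Step 1. Enantioface discrimination may be poor with the β-silyl Grignard reagent, and O-triflation of the magnesium enolate may be incomplete. Fallback (racemic addition and resolution): from 1 and Grignard reagent 3, CuBr·SMe2-catalysed conjugate addition in THF with the same PhNTf2 quench should give racemic 3-{[dimethyl(propan-2-yloxy)silyl]methyl}-3-methylcyclohex-1-en-1-yl trifluoromethanesulfonate F3. Tamao–Fleming oxidation as in step 2 gives racemic 3-(hydroxymethyl)-3-methylcyclohex-1-en-1-yl trifluoromethanesulfonate F4. Preparative chromatography on a chiral stationary phase then separates the enantiomers, and the (R)-alcohol rejoins the route at 6.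

3. Step 9. After chloronium formation the proton may be lost from C9 or C6 instead of from C17, and over-chlorination may compete. Fallback (allylic oxidation and reductive transposition): from 15, catalytic SeO2 with t-BuOOH should hydroxylate the C17 methyl group to [(1R,4aR,5S,8aR)-5-(2-{[tert-butyl(dimethyl)silyl]oxy}ethyl)-6-(hydroxymethyl)-1,4a-dimethyl-1,2,3,4,4a,5,8,8a-octahydronaphthalen-1-yl]methyl acetate F5. Methyl chloroformate and pyridine convert it into the methyl carbonate [(1R,4aR,5S,8aR)-5-(2-{[tert-butyl(dimethyl)silyl]oxy}ethyl)-6-{[(methoxycarbonyl)oxy]methyl}-1,4a-dimethyl-1,2,3,4,4a,5,8,8a-octahydronaphthalen-1-yl]methyl acetate F6. Pd(OAc)2, PBu3 and HCO2NH4 then deliver hydride to C7 of the same π-allyl complex, and the sequence comes back to the route at 17, bypassing 16.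

**Further compounds**
F1 | step 7 | [(1R)-3-(1,3-dioxolan-2-yl)-1-methylcyclohex-2-en-1-yl]methyl acetate | O1CCOC1C2=C[C@](C)(COC(C)=O)CCC2
F2 | step 7 | [(1R,4aR,5R,8aS)-5-(2-{[tert-butyl(dimethyl)silyl]oxy}ethyl)-4a-(1,3-dioxolan-2-yl)-1,6-dimethyl-1,2,3,4,4a,5,8,8a-octahydronaphthalen-1-yl]methyl acetate | CC1=CC[C@H]2[C@](C)(COC(C)=O)CCC[C@@]2(C3OCCO3)[C@@H]1CCO[Si](C)(C)C(C)(C)C
F3 | step 1 | racemic 3-{[dimethyl(propan-2-yloxy)silyl]methyl}-3-methylcyclohex-1-en-1-yl trifluoromethanesulfonate | FC(F)(F)S(=O)(=O)OC1=CC(C)(C[Si](C)(C)OC(C)C)CCC1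
F4 | step 1 | racemic 3-(hydroxymethyl)-3-methylcyclohex-1-en-1-yl trifluoromethanesulfonate | FC(F)(F)S(=O)(=O)OC1=CC(C)(CO)CCC1
F5 | step 9 | [(1R,4aR,5S,8aR)-5-(2-{[tert-butyl(dimethyl)silyl]oxy}ethyl)-6-(hydroxymethyl)-1,4a-dimethyl-1,2,3,4,4a,5,8,8a-octahydronaphthalen-1-yl]methyl acetate | OCC1=CC[C@H]2[C@](C)(COC(C)=O)CCC[C@@]2(C)[C@@H]1CCO[Si](C)(C)C(C)(C)C
F6 | step 9 | [(1R,4aR,5S,8aR)-5-(2-{[tert-butyl(dimethyl)silyl]oxy}ethyl)-6-{[(methoxycarbonyl)oxy]methyl}-1,4a-dimethyl-1,2,3,4,4a,5,8,8a-octahydronaphthalen-1-yl]methyl acetate | COC(=O)OCC1=CC[C@H]2[C@](C)(COC(C)=O)CCC[C@@]2(C)[C@@H]1CCO[Si](C)(C)C(C)(C)C
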